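**Strategy.** The plan cuts both C–O bonds of the peroxide bridge (O1–C6 and O2–C3) of the 1,2-dioxane ring and traces them to H2O2 and an acyclic chain whose C3 and C6 are ordinary carbinol-type centres. The key step exploits the fact that the O1–O2 unit sits between tertiary C6 and secondary C3: H2O2 opens a 2,2-disubstituted epoxide at C6 and the resulting hydroperoxide displaces a C3 mesylate, each with inversion, closing the ring and fixing both centres in one operation. Its precursor is an epoxy mesylate with C4 methyl, an (E)-vinyl iodide side chain and a C1 pivalate, built by Evans aldol, Negishi coupling and Sharpless epoxidation.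

Key step: step 13

Remark (assumptions): locants C1–C12 are those of the target chain (C1 = ester carbon, C3 and C6 = ring carbons on O2 and O1, C7–C12 = side chain); 1-phenylbut-2-yne (25) and acetylene (14) are taken as purchasable. The (E)-iodoalkene is made by syn-carboalumination of a C7–C8≡C9 alkyne, because syn-metallocupration of propyne followed by alkylation would place C7 cis to the metal and give the (Z)-isomer.

**Step 1**
Reactants: 1 propane-1,3-diol
Product: 2 3-hydroxypropyl 2,2-dimethylpropanoate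
Conditions: pivaloyl chloride (1 equiv), 1 (3 equiv), pyridine, CH2Cl2, 0 °C
Reagents that add atoms: pivaloyl chloride, CC(C)(C)C(Cl)=O
Why: Nucleophilic acyl substitution on the symmetric diol used in excess should give mainly the monoester, the bulky pivaloyl group disfavouring a second acylation.

**Step 2**
Reactants: 2 3-hydroxypropyl 2,2-dimethylpropanoate
Product: 3 3-oxopropyl 2,2-dimethylpropanoate
Conditions: TEMPO (cat.), PhI(OAc)2, CH2Cl2, rt
Reagents that add atoms: none
Why: Nitroxyl-catalysed oxidation stops at the aldehyde under base-free conditions, which avoids β-elimination of pivalate from the β-acyloxy aldehyde.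

**Step 3**
Reactants: 3 3-oxopropyl 2,2-dimethylpropanoate; 4 (S)-4-benzyl-3-propionyloxazolidin-2-one
Product: 6 (S)-4-benzyl-3-[(2S,3R)-3-hydroxy-2-methyl-5-(pivaloyloxy)pentanoyl]oxazolidin-2-one, via dibutylboron (Z)-enolate 5 (not isolated)
Conditions: Bu2BOTf, i-Pr2NEt, CH2Cl2, −78 → 0 °C; then 3, −78 → 0 °C; pH 7 buffer, MeOH, 30% H2O2, 0 °C
Reagents that add atoms: none
Why: Evans syn-aldol reaction in which the (Z)-boron enolate reacts through a closed Zimmerman–Traxler transition state on the face away from the benzyl group of the auxiliary, setting C4 (2S of the acyl chain) and C3 (3R) with syn relative and auxiliary-controlled absolute configuration.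

**Step 4**
Reactants: 6 aldol adduct
Product: 7 (S)-4-benzyl-3-[(2S,3R)-2-methyl-5-(pivaloyloxy)-3-(triethylsilyloxy)pentanoyl]oxazolidin-2-one
Conditions: Et3SiOTf, 2,6-lutidine, CH2Cl2, −78 → 0 °C
Reagents that add atoms: triethylsilyl trifluoromethanesulfonate, CC[Si](CC)(CC)OS(=O)(=O)C(F)(F)F
Why: Silyl triflate silylation with a hindered pyridine base is fast at low temperature and avoids retro-aldol cleavage, and the triethylsilyl ether can later be removed by buffered fluoride without touching the pivalate or an epoxide.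

**Step 5**
Reactants: 7 silyl ether
Product: 8 (3R,4R)-5-hydroxy-4-methyl-3-(triethylsilyloxy)pentyl 2,2-dimethylpropanoate
Conditions: LiBH4, MeOH (1 equiv), Et2O, 0 °C
Reagents that add atoms: none
Why: LiBH4 reduces the activated N-acyl oxazolidinone to the primary alcohol much faster than the hindered pivalate, releasing the auxiliary without touching the stereocentres.

**Step 6**
Reactants: 8 primary alcohol
Product: 9 (3R,4S)-5-iodo-4-methyl-3-(triethylsilyloxy)pentyl 2,2-dimethylpropanoate
Conditions: I2, PPh3, imidazole, CH2Cl2, 0 °C → rt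
Reagents that add atoms: iodine, II
Why: Appel-type iodination converts the unhindered primary alcohol into the iodide by SN2 displacement of the alkoxyphosphonium ion, away from both stereocentres.

**Step 7**
Reactants: 9 primary iodide; 10 2-bromoprop-2-en-1-ol
Product: 12 (3R,4R)-6-(hydroxymethyl)-4-methyl-3-(triethylsilyloxy)hept-6-enyl 2,2-dimethylpropanoate, via alkylzinc iodide 11 (not isolated)
Conditions: Zn dust (activated with BrCH2CH2Br and Me3SiCl), LiCl, THF, 40 °C; then 10 (1.3 equiv), Pd(OAc)2 (2 mol%), SPhos (4 mol%), THF, rt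
Reagents that add atoms: none
Why: Direct zinc insertion gives an ester-tolerant alkylzinc iodide, and its Negishi sp3–sp2 coupling with the alkenyl bromide under a biarylphosphine palladium catalyst should outrun protonation by the free allylic hydroxyl, forming the C5–C6 bond without affecting C3 or C4.

**Step 8**
Reactants: 12 2-methylene allylic alcohol
Product: 13 (3R,4R)-5-[(2R)-2-(hydroxymethyl)oxiran-2-yl]-4-methyl-3-(triethylsilyloxy)pentyl 2,2-dimethylpropanoate
Conditions: Ti(Oi-Pr)4 (10 mol%), D-(−)-diethyl tartrate (12 mol%), t-BuOOH (2 equiv, in decane), 4 Å molecular sieves, CH2Cl2, −20 °C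
Reagents that add atoms: tert-butyl hydroperoxide, CC(C)(C)OO
Why: Sharpless asymmetric epoxidation of the 2-substituted allylic alcohol delivers oxygen under reagent control, and the D-(−)-tartrate should give the (2R)-epoxy alcohol, which sets the C6–O stereocentre.

**Step 9**
Reactants: 13 epoxy alcohol; 14 acetylene
Product: 15 (3R,4R,6S)-6-hydroxy-6-(hydroxymethyl)-4-methyl-3-(triethylsilyloxy)non-8-ynyl 2,2-dimethylpropanoate
Conditions: HC≡CLi (4 equiv, from 14 and n-BuLi, THF, −78 °C), BF3·OEt2 (3 equiv), THF, −78 °C; NH4Cl (aq)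
Reagents that add atoms: none
Why: BF3-promoted epoxide opening by lithium acetylide occurs by SN2 attack at the unsubstituted CH2 terminus, so the C6–O bond and configuration are retained while C7–C9 are attached, the excess acetylide covering the free hydroxyl.

**Step 10**
Reactants: 15 alkyne diol
Product: 17 (3R,4R,6S,8E)-6-hydroxy-6-(hydroxymethyl)-9-iodo-4,8-dimethyl-3-(triethylsilyloxy)non-8-enyl 2,2-dimethylpropanoate, via (E)-alkenylalane 16 (not isolated)
Conditions: Me3Al (5 equiv), Cp2ZrCl2 (0.5 equiv), CH2Cl2, 0 °C → rt; then I2, THF, −30 → 0 °C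
Reagents that add atoms: trimethylaluminium, C[Al](C)C; iodine, II
Why: Zirconium-catalysed carboalumination (Negishi) adds methyl and aluminium syn across the terminal alkyne with aluminium on the terminal carbon, and iodinolysis with retention should give only the (E)-2-methyl-1-iodoalkene, the hydroxyls being tolerated as aluminium alkoxides.

**Step 11**
Reactants: 17 vinyl iodide diol
Product: 19 (3R,4R)-5-{(2S)-2-[(E)-3-iodo-2-methylprop-2-enyl]oxiran-2-yl}-4-methyl-3-(triethylsilyloxy)pentyl 2,2-dimethylpropanoate, via primary tosylate 18 (not isolated)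
Conditions: NaH (3 equiv), 1-(p-tolylsulfonyl)imidazole (1.1 equiv), THF, 0 °C → rt
Reagents that add atoms: none
Why: The less hindered primary alkoxide is sulfonylated selectively and the neighbouring tertiary alkoxide closes the epoxide by 3-exo-tet Williamson displacement, so no bond to C6 is broken and the carbinol configuration becomes that of the (S)-epoxide.

**Step 12**
Reactants: 19 silyl-protected epoxide
Product: 21 (3R,4R)-5-{(2S)-2-[(E)-3-iodo-2-methylprop-2-enyl]oxiran-2-yl}-4-methyl-3-(methylsulfonyloxy)pentyl 2,2-dimethylpropanoate, via hydroxy epoxide 20 (not isolated)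
Conditions: Bu4NF, AcOH (1:1), THF, 0 °C; aqueous work-up, crude alcohol then MsCl, Et3N, CH2Cl2, −20 → 0 °C
Reagents that add atoms: methanesulfonyl chloride, CS(=O)(=O)Cl
Why: Acetic-acid-buffered fluoride removes the triethylsilyl ether without generating an alkoxide that could attack the epoxide or the pivalate, and immediate mesylation (O–S bond formation) converts C3–OH with retention into the leaving group before the hydroxy epoxide can cyclise.

**Step 13**
Reactants: 21 epoxy mesylate; 22 hydrogen peroxide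
Product: 24 2-{(3S,4R,6R)-6-(hydroxymethyl)-6-[(E)-3-iodo-2-methylprop-2-enyl]-4-methyl-1,2-dioxan-3-yl}ethyl 2,2-dimethylpropanoate, via β-hydroxy hydroperoxide 23 (not isolated)
Conditions: H2O2 in Et2O (dried, ca. 10 equiv), H3PMo12O40 (5 mol%), Et2O, rt; aqueous work-up; then KOt-Bu (1.05 equiv), 18-crown-6, THF, 0 °C
Reagents that add atoms: none
Why: Protonation of the epoxide by H3PMo12O40 polarises the C6–O bond and H2O2 attacks the tertiary carbon anti to the departing oxygen in a borderline SN2 opening to give hydroperoxide 23 (O1–C6), after which one equivalent of KOt-Bu deprotonates the hydroperoxide and the peroxy anion displaces the C3 mesylate (O2–C3). The closest known reaction types are the heteropolyacid-catalysed perhydrolysis of 2,2-disubstituted epoxides at the more substituted carbon and the base-mediated intramolecular O-alkylation of hydroperoxides by sulfonates. The 1,2-dioxane ring is closed in a 6-exo-tet mode. C6 is controlled by inversion of the (S)-epoxide installed through the Sharpless epoxidation and C3 by inversion of the (R)-mesylate derived from the Evans aldol reaction, so both reach the target configuration while C4 is untouched. The step needs attack at C6 and not at the epoxide CH2, which the better cation-stabilising ability of the fully substituted carbon under acid secures, and O-alkylation by the peroxy anion and not by the primary alkoxide, which the much lower pKa and α-effect nucleophilicity of the hydroperoxide secure when only one equivalent of base is used. C1 is carried as a pivalate-protected alcohol, so there is no acidifying carbonyl next to the mesylate to promote its elimination before the ring closes.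

**Step 14**
Reactants: 24 iodoalkenyl dioxane; 25 1-phenylbut-2-yne
Product: 28 2-{(3S,4R,6R)-6-[(2E,4E)-2,4-dimethyl-6-phenylhexa-2,4-dienyl]-6-(hydroxymethyl)-4-methyl-1,2-dioxan-3-yl}ethyl 2,2-dimethylpropanoate, via alkenylzirconocene chloride 26 (not isolated), via alkenylzinc chloride 27 (not isolated)
Conditions: 25 (3 equiv), Cp2Zr(H)Cl, THF, rt → 40 °C; ZnCl2, THF, 0 °C; then 24, Pd(PPh3)4 (5 mol%), THF, rt
Reagents that add atoms: none
Why: Syn-hydrozirconation of the 2-alkyne places zirconium on the methyl-bearing carbon after equilibration, transmetalation to zinc and Negishi coupling proceed with retention at both alkene carbons to give the (E,E)-diene, and zerovalent palladium should insert into the C–I bond far faster than it attacks the hindered dialkyl peroxide.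

**Step 15**
Reactants: 28 hydroxymethyl diene
Product: 30 2-{(3S,4R,6R)-6-[(2E,4E)-2,4-dimethyl-6-phenylhexa-2,4-dienyl]-6-(iodomethyl)-4-methyl-1,2-dioxan-3-yl}ethyl 2,2-dimethylpropanoate, via neopentyl-type triflate 29 (not isolated)
Conditions: Tf2O, 2,6-lutidine, CH2Cl2, −78 °C; then Bu4NI, −78 °C → rt
Reagents that add atoms: tetrabutylammonium iodide, CCCC[N+](CCCC)(CCCC)CCCC.[I-]
Why: The neopentyl-type primary alcohol is activated as its triflate because only this leaving group is displaced by iodide (Finkelstein-type SN2) at such a hindered carbon near room temperature, and C6 carries no hydrogen, so elimination is impossible.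

**Step 16**
Reactants: 30 primary iodide
Product: 31 2-{(3S,4R,6R)-6-[(2E,4E)-2,4-dimethyl-6-phenylhexa-2,4-dienyl]-4,6-dimethyl-1,2-dioxan-3-yl}ethyl 2,2-dimethylpropanoate
Conditions: Bu3SnH (3 equiv, 0.5 M), Et3B (0.2 equiv), air, toluene, 0 °C
Reagents that add atoms: none
Why: Radical chain dehalogenation in which iodine abstraction by Bu3Sn• gives the primary radical, which at high tin hydride concentration and low temperature should be reduced by hydrogen-atom transfer faster than it attacks the neighbouring O–O bond, as in tin hydride reductions of halomethyl-substituted cyclic peroxides.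

**Step 17**
Reactants: 31 pivalate
Product: 32 2-{(3S,4R,6R)-6-[(2E,4E)-2,4-dimethyl-6-phenylhexa-2,4-dienyl]-4,6-dimethyl-1,2-dioxan-3-yl}ethanol
Conditions: i-Bu2AlH (2.5 equiv), CH2Cl2, −78 °C
Reagents that add atoms: none
Why: i-Bu2AlH cleaves the pivalate reductively at −78 °C, a temperature at which the hindered dialkyl peroxide and the diene are inert, liberating the C1 alcohol without basic conditions.

**Step 18**
Reactants: 32 primary alcohol
Product: 34 2-{(3S,4R,6R)-6-[(2E,4E)-2,4-dimethyl-6-phenylhexa-2,4-dienyl]-4,6-dimethyl-1,2-dioxan-3-yl}acetic acid, via aldehyde 33 (not isolated)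
Conditions: TEMPO (0.2 equiv), PhI(OAc)2 (2.5 equiv), MeCN–H2O (1:1, pH 7 buffer), rt
Reagents that add atoms: water, O
Why: Nitroxyl/hypervalent-iodine oxidation in aqueous acetonitrile takes the primary alcohol through the aldehyde hydrate directly to the acid under near-neutral conditions, so the β-peroxy aldehyde is never exposed to base that would trigger retro-oxa-Michael ring opening.

**Step 19**
Reactants: 34 carboxylic acid
Product: 35 methyl 2-{(3S,4R,6R)-6-[(2E,4E)-2,4-dimethyl-6-phenylhexa-2,4-dienyl]-4,6-dimethyl-1,2-dioxan-3-yl}acetate (target)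
Conditions: Me3SiCHN2, toluene–MeOH (4:1), 0 °C
Reagents that add atoms: (trimethylsilyl)diazomethane, C[Si](C)(C)C=[N+]=[N-]
Why: Methylation of the acid with Me3SiCHN2 in methanol is neutral and fast, leaving the base-sensitive β-peroxy ester, the peroxide and the diene untouched.

**Compound list**

1 | propane-1,3-diol | OCCCO | starting material
2 | 3-hydroxypropyl 2,2-dimethylpropanoate | CC(C)(C)C(=O)OCCCO | intermediate
3 | 3-oxopropyl 2,2-dimethylpropanoate | CC(C)(C)C(=O)OCCC=O | intermediate
4 | (S)-4-benzyl-3-propionyloxazolidin-2-one | CCC(=O)N1[C@@H](Cc2ccccc2)COC1=O | starting material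
5 | dibutylboron (Z)-enolate of 4 (not isolated) | C/C=C(\OB(CCCC)CCCC)N1[C@@H](Cc2ccccc2)COC1=O | intermediate
6 | (S)-4-benzyl-3-[(2S,3R)-3-hydroxy-2-methyl-5-(pivaloyloxy)pentanoyl]oxazolidin-2-one | O=C([C@@H](C)[C@H](O)CCOC(=O)C(C)(C)C)N1[C@@H](Cc2ccccc2)COC1=O | intermediate
7 | (S)-4-benzyl-3-[(2S,3R)-2-methyl-5-(pivaloyloxy)-3-(triethylsilyloxy)pentanoyl]oxazolidin-2-one | O=C([C@@H](C)[C@H](O[Si](CC)(CC)CC)CCOC(=O)C(C)(C)C)N1[C@@H](Cc2ccccc2)COC1=O | intermediate
8 | (3R,4R)-5-hydroxy-4-methyl-3-(triethylsilyloxy)pentyl 2,2-dimethylpropanoate | OC[C@@H](C)[C@H](O[Si](CC)(CC)CC)CCOC(=O)C(C)(C)C | intermediate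
9 | (3R,4S)-5-iodo-4-methyl-3-(triethylsilyloxy)pentyl 2,2-dimethylpropanoate | IC[C@@H](C)[C@H](O[Si](CC)(CC)CC)CCOC(=O)C(C)(C)C | intermediate
10 | 2-bromoprop-2-en-1-ol | OCC(Br)=C | starting material
11 | [(2S,3R)-2-methyl-5-(pivaloyloxy)-3-(triethylsilyloxy)pentyl]zinc iodide (not isolated) | I[Zn]C[C@@H](C)[C@H](O[Si](CC)(CC)CC)CCOC(=O)C(C)(C)C | intermediate
12 | (3R,4R)-6-(hydroxymethyl)-4-methyl-3-(triethylsilyloxy)hept-6-enyl 2,2-dimethylpropanoate | C=C(CO)C[C@@H](C)[C@H](O[Si](CC)(CC)CC)CCOC(=O)C(C)(C)C | intermediate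
13 | (3R,4R)-5-[(2R)-2-(hydroxymethyl)oxiran-2-yl]-4-methyl-3-(triethylsilyloxy)pentyl 2,2-dimethylpropanoate | OC[C@]1(C[C@@H](C)[C@H](O[Si](CC)(CC)CC)CCOC(=O)C(C)(C)C)CO1 | intermediate
14 | acetylene | C#C | starting material
15 | (3R,4R,6S)-6-hydroxy-6-(hydroxymethyl)-4-methyl-3-(triethylsilyloxy)non-8-ynyl 2,2-dimethylpropanoate | OC[C@](O)(C[C@@H](C)[C@H](O[Si](CC)(CC)CC)CCOC(=O)C(C)(C)C)CC#C | intermediate
16 | (E)-C9 dimethylalane of 17 (not isolated; hydroxyls drawn free, present as aluminium alkoxides) | C[Al](C)/C=C(C)/C[C@](O)(CO)C[C@@H](C)[C@H](O[Si](CC)(CC)CC)CCOC(=O)C(C)(C)C | intermediate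
17 | (3R,4R,6S,8E)-6-hydroxy-6-(hydroxymethyl)-9-iodo-4,8-dimethyl-3-(triethylsilyloxy)non-8-enyl 2,2-dimethylpropanoate | OC[C@](O)(C[C@@H](C)[C@H](O[Si](CC)(CC)CC)CCOC(=O)C(C)(C)C)C/C(C)=C/I | intermediate
18 | primary p-toluenesulfonate of 17 (not isolated) | Cc1ccc(cc1)S(=O)(=O)OC[C@](O)(C[C@@H](C)[C@H](O[Si](CC)(CC)CC)CCOC(=O)C(C)(C)C)C/C(C)=C/I | intermediate
19 | (3R,4R)-5-{(2S)-2-[(E)-3-iodo-2-methylprop-2-enyl]oxiran-2-yl}-4-methyl-3-(triethylsilyloxy)pentyl 2,2-dimethylpropanoate | C1O[C@]1(C/C(C)=C/I)C[C@@H](C)[C@H](O[Si](CC)(CC)CC)CCOC(=O)C(C)(C)C | intermediate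
20 | (3R,4R)-3-hydroxy-5-{(2S)-2-[(E)-3-iodo-2-methylprop-2-enyl]oxiran-2-yl}-4-methylpentyl 2,2-dimethylpropanoate (not isolated) | C1O[C@]1(C/C(C)=C/I)C[C@@H](C)[C@H](O)CCOC(=O)C(C)(C)C | intermediate
21 | (3R,4R)-5-{(2S)-2-[(E)-3-iodo-2-methylprop-2-enyl]oxiran-2-yl}-4-methyl-3-(methylsulfonyloxy)pentyl 2,2-dimethylpropanoate (key-step precursor) | C1O[C@]1(C/C(C)=C/I)C[C@@H](C)[C@H](OS(C)(=O)=O)CCOC(=O)C(C)(C)C | intermediate
22 | hydrogen peroxide | OO | starting material
23 | (3R,4R,6R,8E)-6-hydroperoxy-6-(hydroxymethyl)-9-iodo-4,8-dimethyl-3-(methylsulfonyloxy)non-8-enyl 2,2-dimethylpropanoate (not isolated) | OO[C@@](CO)(C/C(C)=C/I)C[C@@H](C)[C@H](OS(C)(=O)=O)CCOC(=O)C(C)(C)C | intermediate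
24 | 2-{(3S,4R,6R)-6-(hydroxymethyl)-6-[(E)-3-iodo-2-methylprop-2-enyl]-4-methyl-1,2-dioxan-3-yl}ethyl 2,2-dimethylpropanoate (key-step product) | CC(C)(C)C(=O)OCC[C@@H]1OO[C@@](CO)(C/C(C)=C/I)C[C@H]1C | intermediate
25 | 1-phenylbut-2-yne | CC#CCc1ccccc1 | starting material
26 | chloro[(E)-4-phenylbut-2-en-2-yl]zirconocene (not isolated) | Cl[Zr](C1C=CC=C1)(C1C=CC=C1)/C(C)=C/Cc1ccccc1 | intermediate
27 | [(E)-4-phenylbut-2-en-2-yl]zinc chloride (not isolated) | Cl[Zn]/C(C)=C/Cc1ccccc1 | intermediate
28 | 2-{(3S,4R,6R)-6-[(2E,4E)-2,4-dimethyl-6-phenylhexa-2,4-dienyl]-6-(hydroxymethyl)-4-methyl-1,2-dioxan-3-yl}ethyl 2,2-dimethylpropanoate | CC(C)(C)C(=O)OCC[C@@H]1OO[C@@](CO)(C/C(C)=C/C(C)=C/Cc2ccccc2)C[C@H]1C | intermediate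
29 | trifluoromethanesulfonate of 28 at the C6 hydroxymethyl group (not isolated) | CC(C)(C)C(=O)OCC[C@@H]1OO[C@@](COS(=O)(=O)C(F)(F)F)(C/C(C)=C/C(C)=C/Cc2ccccc2)C[C@H]1C | intermediate
30 | 2-{(3S,4R,6R)-6-[(2E,4E)-2,4-dimethyl-6-phenylhexa-2,4-dienyl]-6-(iodomethyl)-4-methyl-1,2-dioxan-3-yl}ethyl 2,2-dimethylpropanoate | CC(C)(C)C(=O)OCC[C@@H]1OO[C@@](CI)(C/C(C)=C/C(C)=C/Cc2ccccc2)C[C@H]1C | intermediate
31 | 2-{(3S,4R,6R)-6-[(2E,4E)-2,4-dimethyl-6-phenylhexa-2,4-dienyl]-4,6-dimethyl-1,2-dioxan-3-yl}ethyl 2,2-dimethylpropanoate | CC(C)(C)C(=O)OCC[C@@H]1OO[C@@](C)(C/C(C)=C/C(C)=C/Cc2ccccc2)C[C@H]1C | intermediate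
32 | 2-{(3S,4R,6R)-6-[(2E,4E)-2,4-dimethyl-6-phenylhexa-2,4-dienyl]-4,6-dimethyl-1,2-dioxan-3-yl}ethanol | OCC[C@@H]1OO[C@@](C)(C/C(C)=C/C(C)=C/Cc2ccccc2)C[C@H]1C | intermediate
33 | 2-{(3S,4R,6R)-6-[(2E,4E)-2,4-dimethyl-6-phenylhexa-2,4-dienyl]-4,6-dimethyl-1,2-dioxan-3-yl}acetaldehyde (not isolated) | O=CC[C@@H]1OO[C@@](C)(C/C(C)=C/C(C)=C/Cc2ccccc2)C[C@H]1C | intermediate
34 | 2-{(3S,4R,6R)-6-[(2E,4E)-2,4-dimethyl-6-phenylhexa-2,4-dienyl]-4,6-dimethyl-1,2-dioxan-3-yl}acetic acid | OC(=O)C[C@@H]1OO[C@@](C)(C/C(C)=C/C(C)=C/Cc2ccccc2)C[C@H]1C | intermediate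
35 | methyl 2-{(3S,4R,6R)-6-[(2E,4E)-2,4-dimethyl-6-phenylhexa-2,4-dienyl]-4,6-dimethyl-1,2-dioxan-3-yl}acetate | COC(=O)C[C@@H]1OO[C@@](C)(C/C(C)=C/C(C)=C/Cc2ccccc2)C[C@H]1C | target

**Step count.** Total: 19 steps. Longest linear sequence: 19 steps (1 → 35); the other starting materials enter as purchased.

**Steps most likely to fail**

Step 13 (key step). Under the acid the C6–O bond may ionise before H2O2 arrives, which would scramble C6 or divert the epoxide by hydride shift or hydrolysis. In the basic stage, elimination of the mesylate or attack by the primary alkoxide may compete with peroxide closure. The fallback forms the two C–O bonds in the reverse order. Setting out from mesylate 21, intermolecular SN2 alkylation of 2-methoxyprop-2-yl hydroperoxide (KOt-Bu, 18-crown-6, THF, 0 °C → rt) would give, with inversion at C3 and the epoxide intact, (3S,4R)-5-{(2S)-2-[(E)-3-iodo-2-methylprop-2-enyl]oxiran-2-yl}-3-[(2-methoxypropan-2-yl)peroxy]-4-methylpentyl 2,2-dimethylpropanoate F1. Aqueous AcOH would release the hydroperoxy epoxide (3S,4R)-3-hydroperoxy-5-{(2S)-2-[(E)-3-iodo-2-methylprop-2-enyl]oxiran-2-yl}-4-methylpentyl 2,2-dimethylpropanoate F2. A catalytic sulfonic acid in CH2Cl2 would then trigger intramolecular 6-exo opening of the epoxide at C6, where the tether enforces backside attack and hence inversion. This returns to the route at dioxane 24.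

Step 16. The primary radical next to C6 may attack O1 of the peroxide (3-exo ring opening to an epoxide and an alkoxyl radical) before it is reduced, and reversible addition of stannyl radicals may scramble the diene geometry. The fallback is a polar reduction that avoids radicals. Setting out from alcohol 28, the triflate 29 formed as in step 15 would be treated directly with Bu4NBH4 (THF, rt → 40 °C) for hydride displacement of the sulfonate. This returns to the route at 31 and by-passes iodide 30.

Step 14. Incomplete regiocontrol in the hydrozirconation (zirconium on the benzyl-bearing carbon) would carry an isomeric diene through, and the free hydroxyl of 24 may protonate the alkenylzinc. The fallback is a Suzuki–Miyaura coupling with a boronate of unambiguous constitution, setting out from 24. Purchased prop-2-ynylbenzene would be brominated (NBS, AgNO3 cat., acetone) to (3-bromoprop-2-ynyl)benzene F3. Syn-hydroboration with HBBr2·SMe2 and esterification with pinacol would give (Z)-2-(1-bromo-3-phenylprop-1-enyl)-4,4,5,5-tetramethyl-1,3,2-dioxaborolane F4, with boron on the bromine-bearing carbon. Methylation at the C–Br bond with retention (MeZnCl, Pd(PPh3)4, THF) would give (Z)-4,4,5,5-tetramethyl-2-(4-phenylbut-2-en-2-yl)-1,3,2-dioxaborolane F5. Coupling of F5 with iodide 24 (Pd(dppf)Cl2, aqueous K3PO4, THF, rt) would return to the route at 28.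

**Further compounds**

F1 | step 13 | (3S,4R)-5-{(2S)-2-[(E)-3-iodo-2-methylprop-2-enyl]oxiran-2-yl}-3-[(2-methoxypropan-2-yl)peroxy]-4-methylpentyl 2,2-dimethylpropanoate | C1O[C@]1(C/C(C)=C/I)C[C@@H](C)[C@@H](OOC(C)(C)OC)CCOC(=O)C(C)(C)C
F2 | step 13 | (3S,4R)-3-hydroperoxy-5-{(2S)-2-[(E)-3-iodo-2-methylprop-2-enyl]oxiran-2-yl}-4-methylpentyl 2,2-dimethylpropanoate | C1O[C@]1(C/C(C)=C/I)C[C@@H](C)[C@@H](OO)CCOC(=O)C(C)(C)C
F0 | step 16 | none | none
F3 | step 14 | (3-bromoprop-2-ynyl)benzene | BrC#CCc1ccccc1
F4 | step 14 | (Z)-2-(1-bromo-3-phenylprop-1-enyl)-4,4,5,5-tetramethyl-1,3,2-dioxaborolane | Br/C(=C\Cc1ccccc1)B1OC(C)(C)C(C)(C)O1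
F5 | step 14 | (Z)-4,4,5,5-tetramethyl-2-(4-phenylbut-2-en-2-yl)-1,3,2-dioxaborolane | C/C(=C\Cc1ccccc1)B1OC(C)(C)C(C)(C)O1
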